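**Plan**

- Retrosynthesis: the four methoxymethyl (MOM) ethers come off last. In ring C, C3 (hydroxylated) and C4 (carbonyl) are the dehydrogenated form of an acyloin between two aldehyde carbons, one on C4a of ring A and one on the side chain at the ether carbon C2; this is what allows ring C to be cut at C3–C4 back to a dialdehyde.
- Further cuts: O1–C2 (ring A phenoxide plus the α-bromo arylacetate of ring B), C8–CH2 (Negishi coupling of a ring A iodide with lavandulylzinc iodide), and the bond between the lavandulyl stereocentre and its prenyl CH2 (auxiliary-controlled alkylation).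
- Forward: lavandulyl iodide (steps 1–4), ring B bromo ester (5–7), ring A iodophenol (8–9), ether (10), lavandulyl coupling (11), redox adjustment to the dialdehyde (12–13), carbene-catalysed closure of ring C (14), oxidation to the 3-hydroxychromone (15), deprotection (16).
- Rings A and B are bought as benzenoid starting materials; ring C is the only ring that is made.
- Stereochemistry: the single stereocentre is set by an Evans alkylation in step 2 and no bond to it is touched afterwards; the centres that appear at C2 and C3 are erased in step 15.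

Key step: step 14

Remark: MOM = CH2OCH3; lavandulyl = 5-methyl-2-(prop-1-en-2-yl)hex-4-en-1-yl.
Remark: the (R) descriptor of the lavandulyl centre in the target corresponds to (S)-lavandulol with the same spatial arrangement, because CH2–aryl ranks below isopropenyl whereas CH2–O, CH2–I, CH2–Zn and the acyl carbon rank above it.
Remark: catalyst-bound species of a catalytic cycle (Breslow intermediate, organopalladium species) and metal alkoxides before work-up are treated as mechanism and are not numbered.
Remark: the acyloin from the key step is written as the 3-hydroxy-4-ketone, taken to be the more stable tautomer (aryl ketone conjugated to ring A).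

**Route**

Step 1
Reactants: 1 (S)-4-benzyl-1,3-oxazolidin-2-one; 2 3-methylbut-2-enoyl chloride
Product: 4 (S)-4-benzyl-3-(3-methylbut-2-enoyl)-1,3-oxazolidin-2-one, via lithium oxazolidinide 3 (not isolated)
Conditions: n-BuLi, THF, −78 °C; then 2, −78 → 0 °C
Reagents that add atoms: none
Why: N-acylation of the lithiated Evans oxazolidinone with an acid chloride is the standard entry to such imides; no stereocentre is formed and the auxiliary centre is not touched.

Step 2
Reactants: 4 (S)-4-benzyl-3-(3-methylbut-2-enoyl)-1,3-oxazolidin-2-one; 5 prenyl bromide (1-bromo-3-methylbut-2-ene)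
Product: 7 (S)-4-benzyl-3-[(S)-5-methyl-2-(prop-1-en-2-yl)hex-4-enoyl]-1,3-oxazolidin-2-one, via sodium Z-dienolate 6 (not isolated)
Conditions: NaN(SiMe3)2 (1.1 equiv), THF, −78 °C; then 5, −78 → −45 °C; AcOH quench at −78 °C
Reagents that add atoms: none
Why: Evans asymmetric alkylation in its deconjugative form: γ-deprotonation gives the chelated Z-dienolate, which should be alkylated at the α-carbon on the face away from the benzyl group, so the new centre should be (S) and the former conjugated double bond ends as the isopropenyl group.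

Step 3
Reactants: 7 (S)-4-benzyl-3-[(S)-5-methyl-2-(prop-1-en-2-yl)hex-4-enoyl]-1,3-oxazolidin-2-one
Product: 8 (S)-lavandulol, (S)-5-methyl-2-(prop-1-en-2-yl)hex-4-en-1-ol
Conditions: LiBH4, H2O (1 equiv), Et2O, 0 °C
Reagents that add atoms: none
Why: Reductive cleavage of an N-acyl oxazolidinone by LiBH4 attacks the exocyclic carbonyl and releases the primary alcohol without enolisation, so the α-centre should keep its configuration.

Step 4
Reactants: 8 (S)-lavandulol
Product: 9 (S)-lavandulyl iodide, (S)-6-iodo-2-methyl-5-(prop-1-en-2-yl)hex-2-ene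
Conditions: I2, PPh3, imidazole, CH2Cl2, 0 °C → rt
Reagents that add atoms: iodine, II
Why: Appel-type iodination (Garegg–Samuelsson conditions) is an SN2 displacement at the primary carbon, one bond away from the stereocentre, which is therefore untouched.

Step 5
Reactants: 10 2,4-dihydroxyphenylacetic acid
Product: 11 methyl 2-(2,4-dihydroxyphenyl)acetate
Conditions: MeOH, H2SO4 (cat.), reflux
Reagents that add atoms: methanol, CO
Why: Fischer esterification of an arylacetic acid is routine and leaves the phenols free.

Step 6
Reactants: 11 methyl 2-(2,4-dihydroxyphenyl)acetate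
Product: 12 methyl 2-[2,4-bis(methoxymethoxy)phenyl]acetate
Conditions: MOMCl (2.5 equiv), i-Pr2NEt, CH2Cl2, 0 °C → rt
Reagents that add atoms: chloromethyl methyl ether, COCCl
Why: O-alkylation of phenols with MOMCl and an amine base (Williamson-type acetal ether formation) is standard and both hydroxyls are unhindered.

Step 7
Reactants: 12 methyl 2-[2,4-bis(methoxymethoxy)phenyl]acetate
Product: 14 methyl 2-bromo-2-[2,4-bis(methoxymethoxy)phenyl]acetate (racemic), via lithium ester enolate 13 (not isolated)
Conditions: LiN(SiMe3)2, THF, −78 °C; then NBS, −78 °C; used without storage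
Reagents that add atoms: N-bromosuccinimide, O=C1CCC(=O)N1Br
Why: Electrophilic α-bromination of a preformed ester enolate places bromine at the benzylic carbon and not on the electron-rich ring; the new centre is racemic and is erased in step 15.

Step 8
Reactants: 15 2,4,6-trihydroxybenzaldehyde
Product: 16 2-hydroxy-4,6-bis(methoxymethoxy)benzaldehyde
Conditions: MOMCl (2.1 equiv), i-Pr2NEt, CH2Cl2, 0 °C → rt
Reagents that add atoms: chloromethyl methyl ether, COCCl
Why: Chemoselective O-alkylation: the para hydroxyl and one ortho hydroxyl react, while the remaining ortho hydroxyl is held in a hydrogen bond to the formyl group and should stay free.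

Step 9
Reactants: 16 2-hydroxy-4,6-bis(methoxymethoxy)benzaldehyde
Product: 17 2-hydroxy-3-iodo-4,6-bis(methoxymethoxy)benzaldehyde
Conditions: benzyltrimethylammonium dichloroiodate (1.05 equiv), NaHCO3, CH2Cl2–MeOH, rt
Reagents that add atoms: benzyltrimethylammonium dichloroiodate, C[N+](C)(C)Cc1ccccc1.Cl[I-]Cl
Why: Electrophilic aromatic iodination of an o-hydroxyaryl carbonyl compound of this pattern should go ortho to the chelated hydroxyl (C3), the less crowded of the two open positions, which places the halogen beside the oxygen that later becomes O1.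

Step 10
Reactants: 17 2-hydroxy-3-iodo-4,6-bis(methoxymethoxy)benzaldehyde; 14 methyl 2-bromo-2-[2,4-bis(methoxymethoxy)phenyl]acetate
Product: 18 methyl 2-[2,4-bis(methoxymethoxy)phenyl]-2-[2-formyl-6-iodo-3,5-bis(methoxymethoxy)phenoxy]acetate (racemic)
Conditions: K2CO3, DMF, rt
Reagents that add atoms: none
Why: Williamson ether synthesis: the phenoxide displaces the doubly activated benzylic bromide at room temperature, mild enough that aldol closure of the ester onto the formyl group should not set in; the new ether centre is racemic and is erased in step 15.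

Step 11
Reactants: 18 methyl 2-[2,4-bis(methoxymethoxy)phenyl]-2-[2-formyl-6-iodo-3,5-bis(methoxymethoxy)phenoxy]acetate; 9 (S)-lavandulyl iodide
Product: 20 methyl 2-[2,4-bis(methoxymethoxy)phenyl]-2-{2-formyl-3,5-bis(methoxymethoxy)-6-[(R)-lavandulyl]phenoxy}acetate (both epimers at the ether carbon), via (S)-lavandulylzinc iodide 19 (not isolated)
Conditions: 9, Zn (dust, activated with BrCH2CH2Br and Me3SiCl), LiCl, THF, 40 °C; then 18, Pd(OAc)2 (5 mol %), SPhos (10 mol %), THF, 25 → 50 °C
Reagents that add atoms: none
Why: Negishi sp3–sp2 cross-coupling of a primary alkylzinc iodide, made by oxidative zinc insertion, tolerates the aldehyde, ester and acetals, and the bulky biarylphosphine should drive reductive elimination ahead of β-hydride elimination; the stereocentre sits β to zinc and is not involved.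

Step 12
Reactants: 20 methyl 2-[2,4-bis(methoxymethoxy)phenyl]-2-{2-formyl-3,5-bis(methoxymethoxy)-6-[(R)-lavandulyl]phenoxy}acetate
Product: 21 2-[2,4-bis(methoxymethoxy)phenyl]-2-{2-(hydroxymethyl)-3,5-bis(methoxymethoxy)-6-[(R)-lavandulyl]phenoxy}ethan-1-ol (both epimers at the ether carbon)
Conditions: LiAlH4, THF, 0 °C
Reagents that add atoms: none
Why: Hydride reduction takes the ester and the aldehyde to the two primary alcohols in one operation and leaves acetals, aryl ether and alkenes alone.

Step 13
Reactants: 21 2-[2,4-bis(methoxymethoxy)phenyl]-2-{2-(hydroxymethyl)-3,5-bis(methoxymethoxy)-6-[(R)-lavandulyl]phenoxy}ethan-1-ol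
Product: 22 2-{1-[2,4-bis(methoxymethoxy)phenyl]-2-oxoethoxy}-4,6-bis(methoxymethoxy)-3-[(R)-lavandulyl]benzaldehyde (both epimers at the ether carbon)
Conditions: Dess–Martin periodinane (2.5 equiv), CH2Cl2, 0 °C → rt; crude dialdehyde taken on the same day
Reagents that add atoms: none
Why: Dess–Martin oxidation converts the benzylic and the aliphatic primary alcohol to aldehydes under near-neutral conditions that should spare the enolisable α-aryloxy aldehyde from aldol or over-oxidation.

Step 14
Reactants: 22 2-{1-[2,4-bis(methoxymethoxy)phenyl]-2-oxoethoxy}-4,6-bis(methoxymethoxy)-3-[(R)-lavandulyl]benzaldehyde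
Product: 23 3-hydroxy-8-[(R)-lavandulyl]-5,7-bis(methoxymethoxy)-2-[2,4-bis(methoxymethoxy)phenyl]chroman-4-one (mixture at C2 and C3)
Conditions: 2-(pentafluorophenyl)-6,7-dihydro-5H-pyrrolo[2,1-c][1,2,4]triazol-2-ium tetrafluoroborate (20 mol %), Et3N (20 mol %), degassed toluene (0.01 M), 25 °C, argon
Reagents that add atoms: none
Why: The free triazolylidene adds to the ring A formyl carbon, proton transfer gives the Breslow intermediate, and this acyl-anion equivalent attacks the side-chain aldehyde to form C3–C4 before the carbene is expelled from the acyloin; the reaction type is the carbene-catalysed intramolecular crossed benzoin cyclisation, closest to the closures of 2-(2-oxoalkoxy)benzaldehydes to 3-hydroxychroman-4-ones. Ring C closes in a 6-exo-trig mode. The new centres C2 and C3 are not controlled and need not be, since both become sp2 in step 15, while the lavandulyl centre is remote and carries no acidic hydrogen. The step needs cyclisation to win over bimolecular benzoin coupling, which the six-membered tether and the 0.01 M dilution should secure. It also needs the carbene not to dwell on the side-chain aldehyde, whose Breslow intermediate could expel the ring A phenoxide; the α,α-disubstitution of that aldehyde, the weak base and the proximity of the acceptor are relied on here. The donor–acceptor sense is otherwise uncritical, because the isomeric 4-hydroxy-3-ketone would be oxidised to the same dione in step 15.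

Step 15
Reactants: 23 3-hydroxy-8-[(R)-lavandulyl]-5,7-bis(methoxymethoxy)-2-[2,4-bis(methoxymethoxy)phenyl]chroman-4-one
Product: 25 3-hydroxy-8-[(R)-lavandulyl]-5,7-bis(methoxymethoxy)-2-[2,4-bis(methoxymethoxy)phenyl]-4H-chromen-4-one, via chromane-3,4-dione 24 (not isolated)
Conditions: IBX (1.5 equiv), DMSO, rt
Reagents that add atoms: none
Why: IBX oxidation of an α-hydroxy ketone gives the 1,2-dione, which has an acidic hydrogen at C2 and should tautomerise at once to the 3-hydroxychromone, so all diastereomers converge on one compound.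

Step 16
Reactants: 25 3-hydroxy-8-[(R)-lavandulyl]-5,7-bis(methoxymethoxy)-2-[2,4-bis(methoxymethoxy)phenyl]-4H-chromen-4-one
Product: 26 kushenol C
Conditions: HCl (2 M) in MeOH–THF, 40 °C, stopped as soon as the last acetal is gone
Reagents that add atoms: none
Why: Acid-catalysed acetal exchange with methanol removes aryl MOM ethers under conditions used for prenylated flavonoids, and the short, mild exposure is meant to keep the 7-hydroxyl from adding to the isopropenyl group.

**Compound list**

1 | (S)-4-benzyl-1,3-oxazolidin-2-one | O=C1N[C@@H](Cc2ccccc2)CO1 | starting material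
2 | 3-methylbut-2-enoyl chloride | CC(C)=CC(=O)Cl | starting material
3 | lithium salt of 1 (N-lithio oxazolidinone) | [Li+].O=C1[N-][C@@H](Cc2ccccc2)CO1 | intermediate
4 | (S)-4-benzyl-3-(3-methylbut-2-enoyl)-1,3-oxazolidin-2-one | CC(C)=CC(=O)N1[C@@H](Cc2ccccc2)COC1=O | intermediate
5 | prenyl bromide (1-bromo-3-methylbut-2-ene) | CC(C)=CCBr | starting material
6 | sodium Z-dienolate of 4 | [Na+].[O-]/C(=C\C(C)=C)N1[C@@H](Cc2ccccc2)COC1=O | intermediate
7 | (S)-4-benzyl-3-[(S)-5-methyl-2-(prop-1-en-2-yl)hex-4-enoyl]-1,3-oxazolidin-2-one | C=C(C)[C@H](CC=C(C)C)C(=O)N1[C@@H](Cc2ccccc2)COC1=O | intermediate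
8 | (S)-lavandulol | C=C(C)[C@H](CC=C(C)C)CO | intermediate
9 | (S)-lavandulyl iodide | C=C(C)[C@H](CC=C(C)C)CI | intermediate
10 | 2,4-dihydroxyphenylacetic acid | O=C(O)Cc1ccc(O)cc1O | starting material
11 | methyl 2-(2,4-dihydroxyphenyl)acetate | COC(=O)Cc1ccc(O)cc1O | intermediate
12 | methyl 2-[2,4-bis(methoxymethoxy)phenyl]acetate | COC(=O)Cc1ccc(OCOC)cc1OCOC | intermediate
13 | lithium enolate of 12 | [Li+].[O-]C(OC)=Cc1ccc(OCOC)cc1OCOC | intermediate
14 | methyl 2-bromo-2-[2,4-bis(methoxymethoxy)phenyl]acetate (racemic) | COC(=O)C(Br)c1ccc(OCOC)cc1OCOC | intermediate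
15 | 2,4,6-trihydroxybenzaldehyde | O=Cc1c(O)cc(O)cc1O | starting material
16 | 2-hydroxy-4,6-bis(methoxymethoxy)benzaldehyde | O=Cc1c(O)cc(OCOC)cc1OCOC | intermediate
17 | 2-hydroxy-3-iodo-4,6-bis(methoxymethoxy)benzaldehyde | O=Cc1c(O)c(I)c(OCOC)cc1OCOC | intermediate
18 | methyl 2-[2,4-bis(methoxymethoxy)phenyl]-2-[2-formyl-6-iodo-3,5-bis(methoxymethoxy)phenoxy]acetate (racemic) | COC(=O)C(Oc1c(I)c(OCOC)cc(OCOC)c1C=O)c1ccc(OCOC)cc1OCOC | intermediate
19 | (S)-lavandulylzinc iodide | C=C(C)[C@H](CC=C(C)C)C[Zn]I | intermediate
20 | methyl 2-[2,4-bis(methoxymethoxy)phenyl]-2-{2-formyl-3,5-bis(methoxymethoxy)-6-[(R)-lavandulyl]phenoxy}acetate (epimers at the ether carbon) | C=C(C)[C@H](CC=C(C)C)Cc1c(OCOC)cc(OCOC)c(C=O)c1OC(C(=O)OC)c1ccc(OCOC)cc1OCOC | intermediate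
21 | 2-[2,4-bis(methoxymethoxy)phenyl]-2-{2-(hydroxymethyl)-3,5-bis(methoxymethoxy)-6-[(R)-lavandulyl]phenoxy}ethan-1-ol (epimers at the ether carbon) | C=C(C)[C@H](CC=C(C)C)Cc1c(OCOC)cc(OCOC)c(CO)c1OC(CO)c1ccc(OCOC)cc1OCOC | intermediate
22 | 2-{1-[2,4-bis(methoxymethoxy)phenyl]-2-oxoethoxy}-4,6-bis(methoxymethoxy)-3-[(R)-lavandulyl]benzaldehyde (epimers at the ether carbon) | C=C(C)[C@H](CC=C(C)C)Cc1c(OCOC)cc(OCOC)c(C=O)c1OC(C=O)c1ccc(OCOC)cc1OCOC | intermediate
23 | 3-hydroxy-8-[(R)-lavandulyl]-5,7-bis(methoxymethoxy)-2-[2,4-bis(methoxymethoxy)phenyl]chroman-4-one (mixture at C2 and C3) | C=C(C)[C@H](CC=C(C)C)Cc1c(OCOC)cc(OCOC)c2C(=O)C(O)C(c3ccc(OCOC)cc3OCOC)Oc12 | intermediate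
24 | 8-[(R)-lavandulyl]-5,7-bis(methoxymethoxy)-2-[2,4-bis(methoxymethoxy)phenyl]chromane-3,4-dione | C=C(C)[C@H](CC=C(C)C)Cc1c(OCOC)cc(OCOC)c2C(=O)C(=O)C(c3ccc(OCOC)cc3OCOC)Oc12 | intermediate
25 | 3-hydroxy-8-[(R)-lavandulyl]-5,7-bis(methoxymethoxy)-2-[2,4-bis(methoxymethoxy)phenyl]-4H-chromen-4-one | C=C(C)[C@H](CC=C(C)C)Cc1c(OCOC)cc(OCOC)c2c(=O)c(O)c(-c3ccc(OCOC)cc3OCOC)oc12 | intermediate
26 | kushenol C | C=C(C)[C@H](CC=C(C)C)Cc1c(O)cc(O)c2c(=O)c(O)c(-c3ccc(O)cc3O)oc12 | target

**Totals**

Total step count: 16.
Longest linear sequence: 10 steps (steps 1–4 and 11–16; the ring B branch, steps 5–7 and 10–16, is equally long).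

**Steps most likely to fail, with fallbacks**

Step 14. The carbene may add preferentially to the side-chain aldehyde, and the resulting Breslow intermediate may expel the ring A phenoxide (internal redox to an aryl ester or a coumarin) faster than it closes onto the hindered, electron-rich ring A aldehyde; alternatively neither hindered formyl group may turn over. The fallback sets out from dialdehyde 22 and forms the same C3–C4 bond reductively. SmI2 (2.5 equiv) with t-BuOH in THF at −78 °C should generate the ketyl at the conjugated ring A aldehyde, which adds to the tethered aliphatic aldehyde in an intramolecular pinacol coupling. No acyl-anion equivalent is placed on the carbon next to the aryloxy group. This should give 8-[(R)-lavandulyl]-5,7-bis(methoxymethoxy)-2-[2,4-bis(methoxymethoxy)phenyl]chromane-3,4-diol F1 as a mixture of diastereomers. IBX (3 equiv) in DMSO at rt oxidises both carbinols without glycol cleavage to dione 24, which tautomerises, and the route is rejoined at compound 25.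

Step 11. Oxidative addition and transmetalation at the carbon–iodine bond of 18, flanked by a MOM ether and the branched ether, may be slow enough for β-hydride elimination from the alkylpalladium to consume the zinc reagent and reduce the iodide. The fallback sets out from iodophenol 17 and changes the order of assembly, so that the coupling is done where the iodide has only a hydroxyl as its second neighbour. Compound 17 is coupled with zinc reagent 19 (2.2 equiv, slow addition, the first equivalent being spent on the phenol proton; Pd(OAc)2, SPhos, THF, 25 °C) to give 2-hydroxy-3-[(R)-lavandulyl]-4,6-bis(methoxymethoxy)benzaldehyde F2. Williamson etherification of F2 with bromo ester 14 (K2CO3, DMF, rt) then rejoins the route at compound 20.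

Step 9. The electrophilic iodination may show poor site selectivity, with attack at C5 between the two MOM ethers or double iodination, which would place the lavandulyl group at C6 of the flavonol. The fallback sets out from 16 and fixes the position by symmetry, then chooses the oxygen by sterics. Compound 16 is fully protected (MOMCl, NaH, DMF) to the symmetric 2,4,6-tris(methoxymethoxy)benzaldehyde F3, whose two open ring positions are equivalent. NIS in MeCN gives 3-iodo-2,4,6-tris(methoxymethoxy)benzaldehyde F4. Negishi coupling with 19 (Pd(OAc)2, SPhos, THF) gives 3-[(R)-lavandulyl]-2,4,6-tris(methoxymethoxy)benzaldehyde F5. Brief treatment with HCl in MeOH at rt removes all three MOM groups to 2,4,6-trihydroxy-3-[(R)-lavandulyl]benzaldehyde F6. Reprotection with MOMCl (2.1 equiv) and i-Pr2NEt should take the para hydroxyl and the unhindered ortho hydroxyl and leave the one beside the lavandulyl chain free, which gives the salicylaldehyde F2. Etherification of F2 with 14 (K2CO3, DMF) rejoins the route at compound 20.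

**Further compounds**

F1 | step 14 | 8-[(R)-lavandulyl]-5,7-bis(methoxymethoxy)-2-[2,4-bis(methoxymethoxy)phenyl]chromane-3,4-diol (diastereomers) | C=C(C)[C@H](CC=C(C)C)Cc1c(OCOC)cc(OCOC)c2C(O)C(O)C(c3ccc(OCOC)cc3OCOC)Oc12
F2 | step 11 | 2-hydroxy-3-[(R)-lavandulyl]-4,6-bis(methoxymethoxy)benzaldehyde | C=C(C)[C@H](CC=C(C)C)Cc1c(O)c(C=O)c(OCOC)cc1OCOC
F3 | step 9 | 2,4,6-tris(methoxymethoxy)benzaldehyde | O=Cc1c(OCOC)cc(OCOC)cc1OCOC
F4 | step 9 | 3-iodo-2,4,6-tris(methoxymethoxy)benzaldehyde | O=Cc1c(OCOC)c(I)c(OCOC)cc1OCOC
F5 | step 9 | 3-[(R)-lavandulyl]-2,4,6-tris(methoxymethoxy)benzaldehyde | C=C(C)[C@H](CC=C(C)C)Cc1c(OCOC)c(C=O)c(OCOC)cc1OCOC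
F6 | step 9 | 2,4,6-trihydroxy-3-[(R)-lavandulyl]benzaldehyde | C=C(C)[C@H](CC=C(C)C)Cc1c(O)c(C=O)c(O)cc1O
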